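**Remark on the chemistry (assumption).** The sulfate monoesters 18 and 19 are drawn as free hydrogen sulfates. Both would be handled as sodium salts, and the acid form of 19 would be released only at the end on a strongly acidic ion-exchange resin; this counter-ion exchange is treated as work-up.

## Structural features

The target is a phenylcoumaran: benzene ring A (C3a, C4–C7, C7a) is fused through the C3a–C7a bond to dihydrofuran ring B (O1, C2, C3). Ring A carries a methoxy group at C7 and a 3-(sulfooxy)propyl chain at C5. C2 carries a 4-hydroxy-3-methoxyphenyl group and C3 a hydroxymethyl group. The only stereocentres are the adjacent C2 (S) and C3 (R), trans across ring B. The fragile parts are the primary alkyl hydrogen sulfate (acid-labile, very polar) and the benzylic C2–O1 bond para to a phenol, which can open through a quinone-methide-type pathway. Three hydroxyl groups must be told apart, because only the chain hydroxyl is sulfated. The real difficulty is absolute and relative control at C2/C3 next to two electron-rich arenes, together with the 1,2,3,5-substitution of ring A (O at C7a, OMe at C7, C at C3a, chain at C5). The key step uses the fact that C7a and C7 both bear oxygen and that the O1–C2–C3 unit is a three-atom tether. A 3-alkoxy-4-methoxy-6-chloropyridazine maps onto ring A (C3→C7a, C4→C7, C5→C6, C6→C5), and an alkyne held on the tether supplies C3a and C4. Both stereocentres lie on the tether and can be set in acyclic form.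

## Logic of the disconnections

**19 ⇒ 18.** The two O–CH2Ph bonds (phenol oxygen and hydroxymethyl oxygen) are cut. Benzyl ethers survive every earlier step and come off together under neutral reductive conditions that leave a sulfate salt alone. The forward step must spare the sulfate and the C2–O1 bond.

**18 ⇒ 17.** The O–S bond is cut. The sulfate is the most polar and acid-sensitive group, so it is introduced last but one. This demands that 17 has exactly one free hydroxyl.

**17 ⇒ 13 + 14 (through 16 and 15).** The bond between C5 and the first chain carbon is cut. A cross-coupling at the chlorine left by the key step brings in the whole chain with its oxygen, so 13 needs no further change on ring A. The forward step must couple an electron-rich aryl chloride with an alkylborane, and the silyl group must fall off in the work-up.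

**13 ⇒ 11 (through 12).** C7a–C3a and C5–C4 are cut and N2 is reinserted between the carbons that become C7a and C5. This removes ring A and ring B in one operation and reduces the problem to an acyclic ether carrying both stereocentres. The forward step is thermal, so 11 must not lose its benzylic ether before it cyclises.

**11 ⇒ 8 + 9 (through 10).** The O1–C7a bond is cut. The aryl ether comes from an alkoxide and a chlorodiazine, leaving a simple homopropargylic alcohol. The forward step must attack C3 of 9 and not C6.

**8 ⇒ 5 + 6 (through 7).** The C2–C3 bond is cut. An allenylmetal addition makes this bond and both stereocentres from the single stereocentre of 5. It demands anti selectivity and clean chirality transfer.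

**5 ⇒ 4 ⇒ 3.** The O–S bond of the mesylate is cut, then the enantiomers are separated. The demand is one enantiomer of a small propargylic alcohol in high optical purity.

**3 ⇒ 1 + 2.** The bond between the carbinol carbon and the alkyne is cut, leading to two commercial reagents.

## Other disconnections considered

**Alternative 1:** The C3–C3a bond is traced to a 1,2-shift, so ester A2 comes from the six-membered (S)-flavanone A1, whose C4 becomes the ester carbon. In the forward step PhI(OAc)2 and acid in trimethyl orthoformate would form the enol ether of A1. The trivalent iodine reagent would attack C3 anti to the 2-aryl group, and ring A carbon C4a would migrate from C4 to C3 as iodobenzene leaves.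
- In its favour: C2 is set earlier by an asymmetric conjugate addition or oxa-Michael reaction, and the trans relationship follows from the antiperiplanar migration. Ring A is bought with bromine and methoxy in place, so no regiochemical question like that of step 5 arises. On this point, and on reaction temperature, it is better than the chosen plan.
- Against it: aryl B can migrate instead and the heterocyclic ring can dehydrogenate, which is why the phenol must be an electron-poor mesylate that later needs strongly basic removal. Acid can open A1 by retro-oxa-Michael reaction and erode optical purity. A2 still needs ester reduction, O-protection, the same cross-coupling and the same endgame.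
- Comparison: structurally it reshapes an existing ring, whereas step 6 builds rings A and B together. Mechanistically it is a cationic rearrangement with a migratory-aptitude competition against a tether-controlled pericyclic step. Step economy is about equal.

**Alternative 2:** C2–C3 and O1–C2 are cut. Product A6 would come from o-quinone methide A4, released from sulfone A3 by Cs2CO3, and the ylide of sulfonium salt A5. The ylide carbon would add to the methide carbon and the phenoxide would displace the sulfide.
- In its favour: room temperature, a convergent union, and the C5 chain already in place, so no cross-coupling follows. In mildness and in steps after the key step it is better than the chosen plan. Its trans selectivity (anti-betaine, SN2 closure) is equal.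
- Against it: both stereocentres are created in this step, so absolute control rests on a chiral sulfide or catalyst, which is less secure than the chirality transfer of step 4. A4 carries an alkyl and not an aryl group on the methide carbon and can tautomerise to a hydroxystyrene. A3 itself needs several steps.
- Comparison: it forms ring B only and needs ring A preassembled. It is an ionic Michael/SN2 cascade against a cycloaddition. The step count would probably be similar once A3 is made.

**Alternative 3:** O1–C2 and the C3–ester carbon bond are cut. Ester A8 would come from 2-hydroxystilbene A7 by oxypalladation with divalent palladium (Pd(OCOCF3)2, chiral bis(oxazoline)), CO insertion into the C3–palladium bond and methanolysis.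
- In its favour: it is catalytic in chirality and builds ring B, both stereocentres and the ester carbon in one step from an easily made alkene. On paper it is the shortest route, so better in step economy.
- Against it: the closure is 5-endo with respect to the alkene. The C3–palladium intermediate has a hydrogen on C2, and β-hydride elimination, which would aromatise ring B, is its usual fate. The trans product needs anti-oxypalladation followed by retentive carbonylation. Enantiofacial control on such an electron-rich stilbene has no close precedent.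
- Comparison: structurally equal in what it delivers after ester reduction. Mechanistically it is the least secure of the four. The chosen plan spends stoichiometric chirality but uses steps of known type.

Key step: step 6

## Route

**Step 1**
Reactants: 1 benzyloxyacetaldehyde; 2 ethynylmagnesium bromide
Product: 3 rac-1-(benzyloxy)but-3-yn-2-ol
Conditions: HC≡CMgBr (0.5 M in THF, 1.2 equiv), THF, −78 → 0 °C; aq. work-up
Reagents that add atoms: none
Why: Nucleophilic 1,2-addition of an alkynyl Grignard reagent to an aldehyde; no stereocontrol is sought because the racemate is resolved in step 2.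

**Step 2**
Reactants: 3 rac-1-(benzyloxy)but-3-yn-2-ol
Product: 4 (S)-1-(benzyloxy)but-3-yn-2-ol
Conditions: lipase from Burkholderia cepacia, vinyl acetate, MTBE, 30 °C, stopped just beyond half conversion; chromatography
Reagents that add atoms: none
Why: Lipase-catalysed kinetic resolution by transesterification with an irreversible acyl donor; by the Kazlauskas model (benzyloxymethyl as large, ethynyl as medium group) the (R)-alcohol should be acetylated and the (S)-alcohol left. Running past half conversion raises the optical purity of the slow enantiomer, which is the one needed.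

**Step 3**
Reactants: 4 (S)-1-(benzyloxy)but-3-yn-2-ol
Product: 5 (S)-1-(benzyloxy)but-3-yn-2-yl methanesulfonate
Conditions: MsCl, Et3N, CH2Cl2, −78 → −40 °C; used at once
Reagents that add atoms: methanesulfonyl chloride, CS(=O)(=O)Cl
Why: O-Sulfonylation at oxygen leaves the C–O bond untouched, so the (S) configuration is retained; the labile propargylic mesylate is kept cold and not stored.

**Step 4**
Reactants: 5 (S)-1-(benzyloxy)but-3-yn-2-yl methanesulfonate; 6 4-benzyloxy-3-methoxybenzaldehyde
Product: 8 (1S,2R)-1-[4-(benzyloxy)-3-methoxyphenyl]-2-[(benzyloxy)methyl]but-3-yn-1-ol, via allenylzinc reagent 7 (not isolated)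
Conditions: Pd(OAc)2 (5 mol %), PPh3 (5 mol %), Et2Zn (3 equiv), THF, −78 → −20 °C; aq. work-up
Reagents that add atoms: none
Why: Marshall propargylation: zerovalent palladium (from Pd(OAc)2, PPh3 and Et2Zn) adds to 5 in the anti SN2' sense, transmetalation gives the (P)-allenylzinc 7, and 7 adds to 6 by SE2' through a closed six-membered transition state on the face that carries zinc. The net inversion at the mesylate carbon sets the propargylic carbon as R, and the aryl group lying away from the benzyloxymethyl group in that transition state sets the carbinol carbon as S (anti).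

**Step 5**
Reactants: 8 (1S,2R)-1-[4-(benzyloxy)-3-methoxyphenyl]-2-[(benzyloxy)methyl]but-3-yn-1-ol; 9 3,6-dichloro-4-methoxypyridazine
Product: 11 3-{[(1S,2R)-1-[4-(benzyloxy)-3-methoxyphenyl]-2-[(benzyloxy)methyl]but-3-yn-1-yl]oxy}-6-chloro-4-methoxypyridazine, via sodium alkoxide 10 (not isolated)
Conditions: NaH (1.05 equiv), THF, 0 °C; then 9 (1.1 equiv), 0 → 25 °C
Reagents that add atoms: none
Why: Nucleophilic aromatic substitution (addition–elimination) of a chlorodiazine by an alkoxide; the stereocentres are not involved. C3 should be preferred over C6 because N1, which activates C6, is para to the 4-methoxy group and receives its lone-pair donation while N2, which activates C3, is meta to it, and because the sodium ion held by the methoxy oxygen can deliver the alkoxide to the neighbouring carbon in a weakly polar solvent.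

**Step 6**
Reactants: 11 3-{[(1S,2R)-1-[4-(benzyloxy)-3-methoxyphenyl]-2-[(benzyloxy)methyl]but-3-yn-1-yl]oxy}-6-chloro-4-methoxypyridazine
Product: 13 (2S,3R)-2-[4-(benzyloxy)-3-methoxyphenyl]-3-[(benzyloxy)methyl]-5-chloro-7-methoxy-2,3-dihydro-1-benzofuran, via bridged diazabicyclooctatriene 12 (not isolated)
Conditions: degassed 1,2-dichlorobenzene (0.02 M), 2,6-di-tert-butyl-4-methylpyridine (0.2 equiv), argon, 180 °C
Reagents that add atoms: none
Why: The chlorodiazine acts as the 4π component through C3 and C6 and the tethered terminal alkyne as the 2π component in an intramolecular inverse-electron-demand Diels–Alder reaction: the internal alkyne carbon bonds to C3 (new C7a–C3a) and the terminal carbon to C6 (new C5–C4), giving the 2,3-diazabicyclo[2.2.2]octatriene 12, which loses N2 by retro-[4+2] and aromatises irreversibly. The closest known reaction type is the thermal cyclisation of 3-(alk-3-ynyloxy)-6-chloropyridazines to 5-chloro-2,3-dihydrobenzofurans. Ring B closes as the five-membered ring fused at the new C7a–C3a bond, a 5-exo-dig mode for the alkyne with the O1–C2–C3 tether inside the ring; ring A is the six-membered ring of the [4+2] adduct, made aromatic by the cycloreversion. No stereocentre is formed: the bridgehead centres of 12 vanish with N2, so either face of the diazine may react, and C2 and C3 sit on the tether, are not enolisable and carry their anti relationship into the trans product. The step needs regioselectivity, which the three-atom tether enforces because only the fused orientation reaches C3 and C6, and chemoselectivity against cleavage of the benzylic C2–O bond, which the acid-free medium with a hindered base is meant to secure. The two tether substituents favour the folded reactive conformer, and the chlorine at C6 both lowers the diene LUMO and remains as the handle at C5.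

**Step 7**
Reactants: 13 (2S,3R)-2-[4-(benzyloxy)-3-methoxyphenyl]-3-[(benzyloxy)methyl]-5-chloro-7-methoxy-2,3-dihydro-1-benzofuran; 14 allyloxytrimethylsilane
Product: 17 3-[(2S,3R)-2-[4-(benzyloxy)-3-methoxyphenyl]-3-[(benzyloxy)methyl]-7-methoxy-2,3-dihydro-1-benzofuran-5-yl]propan-1-ol, via B-alkyl-9-BBN 15 (not isolated), via trimethylsilyl ether 16 (not isolated)
Conditions: 14, 9-BBN (0.5 M in THF), 0 → 25 °C; then 13, Pd(OAc)2 (4 mol %), SPhos (8 mol %), K3PO4 (3 equiv), THF/H2O, 65 °C; work-up K2CO3 (cat.), MeOH, 25 °C
Reagents that add atoms: none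
Why: Anti-Markovnikov hydroboration of 14 puts boron on the terminal carbon (15), and a B-alkyl Suzuki–Miyaura coupling with the electron-rich aryl chloride, made feasible by the dialkylbiarylphosphine on palladium, forms the C5–alkyl bond (16). The labile trimethylsilyl ether is methanolysed in the work-up, so the primary alcohol is obtained without a separate deprotection step.

**Step 8**
Reactants: 17 3-[(2S,3R)-2-[4-(benzyloxy)-3-methoxyphenyl]-3-[(benzyloxy)methyl]-7-methoxy-2,3-dihydro-1-benzofuran-5-yl]propan-1-ol
Product: 18 3-[(2S,3R)-2-[4-(benzyloxy)-3-methoxyphenyl]-3-[(benzyloxy)methyl]-7-methoxy-2,3-dihydro-1-benzofuran-5-yl]propyl hydrogen sulfate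
Conditions: SO3·pyridine (3 equiv), DMF, 25 °C; aq. NaHCO3
Reagents that add atoms: sulfur trioxide–pyridine complex, O=S(=O)([O-])[n+]1ccccc1
Why: O-Sulfation of an alcohol with a sulfur trioxide–amine complex; 17 has a single free hydroxyl, so no selectivity is needed. The bicarbonate work-up keeps the monoester as a stable salt and removes pyridine, which would inhibit the palladium catalyst of step 9.

**Step 9**
Reactants: 18 3-[(2S,3R)-2-[4-(benzyloxy)-3-methoxyphenyl]-3-[(benzyloxy)methyl]-7-methoxy-2,3-dihydro-1-benzofuran-5-yl]propyl hydrogen sulfate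
Product: 19 3-[(2S,3R)-2-(4-hydroxy-3-methoxyphenyl)-3-(hydroxymethyl)-7-methoxy-2,3-dihydro-1-benzofuran-5-yl]propyl hydrogen sulfate
Conditions: H2 (1 atm), 10% Pd/C, MeOH, 25 °C; cation-exchange resin (H+ form), 0 °C
Reagents that add atoms: none
Why: Catalytic hydrogenolysis of one aryl benzyl ether and one alkyl benzyl ether under neutral conditions, a standard last step for sulfated polyols. The sulfate salt, the aryl methyl ethers and, at ambient pressure and temperature, the benzylic C2–O1 bond of ring B should be untouched, so both stereocentres are kept.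

## Compound list

1 | benzyloxyacetaldehyde | O=CCOCc1ccccc1 | starting material
2 | ethynylmagnesium bromide | C#C[Mg]Br | starting material
3 | rac-1-(benzyloxy)but-3-yn-2-ol | C#CC(O)COCc1ccccc1 | intermediate
4 | (S)-1-(benzyloxy)but-3-yn-2-ol | C#C[C@H](O)COCc1ccccc1 | intermediate
5 | (S)-1-(benzyloxy)but-3-yn-2-yl methanesulfonate | C#C[C@H](OS(C)(=O)=O)COCc1ccccc1 | intermediate
6 | 4-benzyloxy-3-methoxybenzaldehyde | COc1cc(C=O)ccc1OCc1ccccc1 | starting material
7 | (P)-[4-(benzyloxy)buta-1,2-dien-1-yl](ethyl)zinc | CC[Zn]C([H])=[C@@]=C([H])COCc1ccccc1 | intermediate (not isolated)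
8 | (1S,2R)-1-[4-(benzyloxy)-3-methoxyphenyl]-2-[(benzyloxy)methyl]but-3-yn-1-ol (anti) | COc1cc([C@@H](O)[C@@H](COCc2ccccc2)C#C)ccc1OCc1ccccc1 | intermediate
9 | 3,6-dichloro-4-methoxypyridazine | COc1cc(Cl)nnc1Cl | starting material
10 | sodium (1S,2R)-1-[4-(benzyloxy)-3-methoxyphenyl]-2-[(benzyloxy)methyl]but-3-yn-1-olate | COc1cc([C@@H]([O-])[C@@H](COCc2ccccc2)C#C)ccc1OCc1ccccc1.[Na+] | intermediate (not isolated)
11 | 3-{[(1S,2R)-1-[4-(benzyloxy)-3-methoxyphenyl]-2-[(benzyloxy)methyl]but-3-yn-1-yl]oxy}-6-chloro-4-methoxypyridazine | COc1cc([C@@H](Oc2nnc(Cl)cc2OC)[C@@H](COCc2ccccc2)C#C)ccc1OCc1ccccc1 | intermediate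
12 | bridged 2,3-diazabicyclo[2.2.2]octa-2,5,7-triene cycloadduct of 11 (diazine C3 bonded to the internal and C6 to the terminal alkyne carbon; bridgehead configuration not defined) | COC1=CC2(Cl)N=NC13O[C@H](c4ccc(OCc5ccccc5)c(OC)c4)[C@@H](COCc4ccccc4)C3=C2 | intermediate (not isolated)
13 | (2S,3R)-2-[4-(benzyloxy)-3-methoxyphenyl]-3-[(benzyloxy)methyl]-5-chloro-7-methoxy-2,3-dihydro-1-benzofuran (trans) | COc1cc([C@H]2Oc3c(OC)cc(Cl)cc3[C@@H]2COCc2ccccc2)ccc1OCc1ccccc1 | intermediate
14 | allyloxytrimethylsilane | C=CCO[Si](C)(C)C | starting material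
15 | 9-[3-(trimethylsilyloxy)propyl]-9-borabicyclo[3.3.1]nonane | C[Si](C)(C)OCCCB1C2CCCC1CCC2 | intermediate (not isolated)
16 | (2S,3R)-2-[4-(benzyloxy)-3-methoxyphenyl]-3-[(benzyloxy)methyl]-7-methoxy-5-[3-(trimethylsilyloxy)propyl]-2,3-dihydro-1-benzofuran | COc1cc([C@H]2Oc3c(OC)cc(CCCO[Si](C)(C)C)cc3[C@@H]2COCc2ccccc2)ccc1OCc1ccccc1 | intermediate (not isolated)
17 | 3-[(2S,3R)-2-[4-(benzyloxy)-3-methoxyphenyl]-3-[(benzyloxy)methyl]-7-methoxy-2,3-dihydro-1-benzofuran-5-yl]propan-1-ol | COc1cc([C@H]2Oc3c(OC)cc(CCCO)cc3[C@@H]2COCc2ccccc2)ccc1OCc1ccccc1 | intermediate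
18 | 3-[(2S,3R)-2-[4-(benzyloxy)-3-methoxyphenyl]-3-[(benzyloxy)methyl]-7-methoxy-2,3-dihydro-1-benzofuran-5-yl]propyl hydrogen sulfate | COc1cc([C@H]2Oc3c(OC)cc(CCCOS(=O)(=O)O)cc3[C@@H]2COCc2ccccc2)ccc1OCc1ccccc1 | intermediate
19 | 3-[(2S,3R)-2-(4-hydroxy-3-methoxyphenyl)-3-(hydroxymethyl)-7-methoxy-2,3-dihydro-1-benzofuran-5-yl]propyl hydrogen sulfate | COc1cc([C@H]2Oc3c(OC)cc(CCCOS(=O)(=O)O)cc3[C@@H]2CO)ccc1O | target

## Step count and least certain steps

Total: 9 steps. Longest linear sequence: 9 steps (1 → 19); 2, 6, 9 and 14 are bought.

**Step 6 (key step).** The cycloaddition is slowed by the two oxygen donors on the diazine, and at the temperature it needs the benzylic C2–O1 bond may cleave first. This could happen by ionisation assisted by the para-benzyloxy group or by syn-elimination of the propargylic hydrogen through the diazine nitrogen, so substrate would be consumed without ring closure. The fallback makes the aryl group electron-poor during the thermal step. It sets out from 5 and comes back at 13.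
- The addition of step 4 is run with 4-formyl-2-methoxyphenyl 4-methylbenzenesulfonate F1, a more electrophilic aldehyde. It should give 4-[(1S,2R)-2-[(benzyloxy)methyl]-1-hydroxybut-3-yn-1-yl]-2-methoxyphenyl 4-methylbenzenesulfonate F2.
- Its sodium alkoxide F3 (NaH, THF, 0 °C, not isolated) with 9 should give 4-[(1S,2R)-2-[(benzyloxy)methyl]-1-[(6-chloro-4-methoxypyridazin-3-yl)oxy]but-3-yn-1-yl]-2-methoxyphenyl 4-methylbenzenesulfonate F4.
- Heating as in step 6 should lead, through the bridged diazabicyclooctatriene F5 (not isolated), to 4-[(2S,3R)-3-[(benzyloxy)methyl]-5-chloro-7-methoxy-2,3-dihydro-1-benzofuran-2-yl]-2-methoxyphenyl 4-methylbenzenesulfonate F6.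
- KOH in MeOH/THF at 60 °C frees 4-[(2S,3R)-3-[(benzyloxy)methyl]-5-chloro-7-methoxy-2,3-dihydro-1-benzofuran-2-yl]-2-methoxyphenol F7, and BnBr with K2CO3 in DMF gives 13.

**Step 5.** The hindered secondary alkoxide may attack C6, the less crowded carbon, instead of C3, or may displace both chlorines; the site of attachment would be checked by HMBC before step 6. The fallback fixes the site by leaving-group ability and moves the regiochemical question to a cheap fragment. It sets out from 9 and comes back at 11.
- NaSMe (1 equiv, THF, −20 °C) followed by separation and assignment of the regioisomers gives 6-chloro-4-methoxy-3-(methylsulfanyl)pyridazine F8.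
- mCPBA (2.2 equiv, CH2Cl2) gives 6-chloro-4-methoxy-3-(methylsulfonyl)pyridazine F9.
- Alkoxide 10 should displace the sulfinate at C3 much faster than the chloride at C6, giving 11.

**Step 4.** The transient allenylzinc may lose configurational integrity, or may eliminate benzyloxide through its propargylic tautomer, before the electron-rich and therefore slow aldehyde captures it; the anti/syn ratio may also erode. The fallback changes the organometallic and the way it is made. It sets out from 5 and 6 and comes back at 8. With Pd(dppf)Cl2 (5 mol %) and indium monoiodide InI (1.5 equiv) in THF/HMPA at 25 °C, the allenylpalladium is reduced to a transient, more covalent trivalent indium species, [(P)-4-(benzyloxy)buta-1,2-dien-1-yl]indium iodide methanesulfonate F10 (not isolated). It should add through the same closed transition state, with the same sense of chirality transfer, to give 8.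

**Step 2.** The lipase may discriminate the two enantiomers of this substrate too weakly, so that high optical purity costs most of the material. The fallback replaces resolution by enantioselective reduction. It sets out from 3 and comes back at 4. Dess–Martin periodinane (CH2Cl2, 0 °C) gives 1-(benzyloxy)but-3-yn-2-one F11. Midland reduction with B-isopinocampheyl-9-BBN derived from (+)-α-pinene (THF, 25 °C) treats the alkynyl group as the small substituent and should give 4.

**Step 9.** Hydrogenolysis may stall on the strongly adsorbing anionic sulfate. The sulfate may be lost by solvolysis if the medium turns acidic. Prolonged exposure may begin to open ring B at C2–O1. The fallback removes the benzyl groups before the sulfate exists and ends with a methanolysis. It sets out from 17 and comes back at 19.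
- TBDPSCl and imidazole (DMF) give the tert-butyldiphenylsilyl ether F12 of 17.
- H2 with 10% Pd/C in EtOAc gives the phenol–alcohol F13.
- Ac2O, pyridine and DMAP give the diacetate F14.
- HF·pyridine in THF/pyridine frees the chain alcohol F15.
- SO3·pyridine gives the diacetate hydrogen sulfate F16.
- K2CO3 in MeOH at 0 °C removes both acetates to give 19.

## Further compounds

F1 | step 6 | 4-formyl-2-methoxyphenyl 4-methylbenzenesulfonate | COc1cc(C=O)ccc1OS(=O)(=O)c1ccc(C)cc1
F2 | step 6 | 4-[(1S,2R)-2-[(benzyloxy)methyl]-1-hydroxybut-3-yn-1-yl]-2-methoxyphenyl 4-methylbenzenesulfonate | COc1cc([C@@H](O)[C@@H](COCc2ccccc2)C#C)ccc1OS(=O)(=O)c1ccc(C)cc1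
F3 | step 6 | sodium alkoxide of F2 | COc1cc([C@@H]([O-])[C@@H](COCc2ccccc2)C#C)ccc1OS(=O)(=O)c1ccc(C)cc1.[Na+]
F4 | step 6 | 4-[(1S,2R)-2-[(benzyloxy)methyl]-1-[(6-chloro-4-methoxypyridazin-3-yl)oxy]but-3-yn-1-yl]-2-methoxyphenyl 4-methylbenzenesulfonate | COc1cc([C@@H](Oc2nnc(Cl)cc2OC)[C@@H](COCc2ccccc2)C#C)ccc1OS(=O)(=O)c1ccc(C)cc1
F5 | step 6 | bridged 2,3-diazabicyclo[2.2.2]octa-2,5,7-triene cycloadduct of F4 (bridgehead configuration not defined) | COC1=CC2(Cl)N=NC13O[C@H](c4ccc(OS(=O)(=O)c5ccc(C)cc5)c(OC)c4)[C@@H](COCc4ccccc4)C3=C2
F6 | step 6 | 4-[(2S,3R)-3-[(benzyloxy)methyl]-5-chloro-7-methoxy-2,3-dihydro-1-benzofuran-2-yl]-2-methoxyphenyl 4-methylbenzenesulfonate | COc1cc([C@H]2Oc3c(OC)cc(Cl)cc3[C@@H]2COCc2ccccc2)ccc1OS(=O)(=O)c1ccc(C)cc1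
F7 | step 6 | 4-[(2S,3R)-3-[(benzyloxy)methyl]-5-chloro-7-methoxy-2,3-dihydro-1-benzofuran-2-yl]-2-methoxyphenol | COc1cc([C@H]2Oc3c(OC)cc(Cl)cc3[C@@H]2COCc2ccccc2)ccc1O
F8 | step 5 | 6-chloro-4-methoxy-3-(methylsulfanyl)pyridazine | COc1cc(Cl)nnc1SC
F9 | step 5 | 6-chloro-4-methoxy-3-(methylsulfonyl)pyridazine | COc1cc(Cl)nnc1S(C)(=O)=O
F10 | step 4 | [(P)-4-(benzyloxy)buta-1,2-dien-1-yl]indium iodide methanesulfonate | CS(=O)(=O)O[In](I)C([H])=[C@@]=C([H])COCc1ccccc1
F11 | step 2 | 1-(benzyloxy)but-3-yn-2-one | C#CC(=O)COCc1ccccc1
F12 | step 9 | (2S,3R)-2-[4-(benzyloxy)-3-methoxyphenyl]-3-[(benzyloxy)methyl]-5-[3-(tert-butyldiphenylsilyloxy)propyl]-7-methoxy-2,3-dihydro-1-benzofuran | COc1cc([C@H]2Oc3c(OC)cc(CCCO[Si](c4ccccc4)(c4ccccc4)C(C)(C)C)cc3[C@@H]2COCc2ccccc2)ccc1OCc1ccccc1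
F13 | step 9 | 4-[(2S,3R)-5-[3-(tert-butyldiphenylsilyloxy)propyl]-3-(hydroxymethyl)-7-methoxy-2,3-dihydro-1-benzofuran-2-yl]-2-methoxyphenol | COc1cc([C@H]2Oc3c(OC)cc(CCCO[Si](c4ccccc4)(c4ccccc4)C(C)(C)C)cc3[C@@H]2CO)ccc1O
F14 | step 9 | 4-[(2S,3R)-3-(acetoxymethyl)-5-[3-(tert-butyldiphenylsilyloxy)propyl]-7-methoxy-2,3-dihydro-1-benzofuran-2-yl]-2-methoxyphenyl acetate | COc1cc([C@H]2Oc3c(OC)cc(CCCO[Si](c4ccccc4)(c4ccccc4)C(C)(C)C)cc3[C@@H]2COC(C)=O)ccc1OC(C)=O
F15 | step 9 | 4-[(2S,3R)-3-(acetoxymethyl)-5-(3-hydroxypropyl)-7-methoxy-2,3-dihydro-1-benzofuran-2-yl]-2-methoxyphenyl acetate | COc1cc([C@H]2Oc3c(OC)cc(CCCO)cc3[C@@H]2COC(C)=O)ccc1OC(C)=O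
F16 | step 9 | 3-[(2S,3R)-2-(4-acetoxy-3-methoxyphenyl)-3-(acetoxymethyl)-7-methoxy-2,3-dihydro-1-benzofuran-5-yl]propyl hydrogen sulfate | COc1cc([C@H]2Oc3c(OC)cc(CCCOS(=O)(=O)O)cc3[C@@H]2COC(C)=O)ccc1OC(C)=O
A1 | alternative 1 | (S)-6-bromo-8-methoxy-2-[3-methoxy-4-(methylsulfonyloxy)phenyl]chroman-4-one | O=C1C[C@@H](c2ccc(OS(C)(=O)=O)c(OC)c2)Oc2c(OC)cc(Br)cc21
A2 | alternative 1 | methyl (2S,3S)-5-bromo-7-methoxy-2-[3-methoxy-4-(methylsulfonyloxy)phenyl]-2,3-dihydro-1-benzofuran-3-carboxylate (trans) | COc1cc([C@H]2Oc3c(OC)cc(Br)cc3[C@@H]2C(=O)OC)ccc1OS(C)(=O)=O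
A3 | alternative 2 | 2-[2-(benzyloxy)-1-(4-methylbenzenesulfonyl)ethyl]-4-[3-(tert-butyldimethylsilyloxy)propyl]-6-methoxyphenol (racemic) | Cc1ccc(cc1)S(=O)(=O)C(COCc1ccccc1)c1cc(CCCO[Si](C)(C)C(C)(C)C)cc(OC)c1O
A4 | alternative 2 | 6-[2-(benzyloxy)ethylidene]-4-[3-(tert-butyldimethylsilyloxy)propyl]-2-methoxycyclohexa-2,4-dien-1-one | COC1=CC(CCCO[Si](C)(C)C(C)(C)C)=CC(=CCOCc2ccccc2)C1=O
A5 | alternative 2 | 1-[4-(benzyloxy)-3-methoxybenzyl]thiolan-1-ium bromide (simplest carrier; a chiral sulfide would be needed for absolute control) | COc1cc(C[S+]2CCCC2)ccc1OCc1ccccc1.[Br-]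
A6 | alternative 2 | (2S,3R)-2-[4-(benzyloxy)-3-methoxyphenyl]-3-[(benzyloxy)methyl]-5-[3-(tert-butyldimethylsilyloxy)propyl]-7-methoxy-2,3-dihydro-1-benzofuran (trans) | COc1cc([C@H]2Oc3c(OC)cc(CCCO[Si](C)(C)C(C)(C)C)cc3[C@@H]2COCc2ccccc2)ccc1OCc1ccccc1
A7 | alternative 3 | 2-[(E)-2-[4-(benzyloxy)-3-methoxyphenyl]ethenyl]-4-[3-(tert-butyldimethylsilyloxy)propyl]-6-methoxyphenol | COc1cc(/C=C/c2cc(CCCO[Si](C)(C)C(C)(C)C)cc(OC)c2O)ccc1OCc1ccccc1
A8 | alternative 3 | methyl (2S,3S)-2-[4-(benzyloxy)-3-methoxyphenyl]-5-[3-(tert-butyldimethylsilyloxy)propyl]-7-methoxy-2,3-dihydro-1-benzofuran-3-carboxylate (trans) | COc1cc([C@H]2Oc3c(OC)cc(CCCO[Si](C)(C)C(C)(C)C)cc3[C@@H]2C(=O)OC)ccc1OCc1ccccc1
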